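**Strategy.** Ring C is cut at C3–C4 and O1–C2. The C4 carbonyl carbon is attached to C4a, next to C8a and its oxygen, so a salicylaldehyde of ring A can use that phenol to steer rhodium into the formyl C–H bond. An aroyl sulfoxonium ylide then supplies C3 as a carbene carbon together with C2 and ring B, and the same phenol closes the pyranone by cyclodehydration, all in one operation. The aldehyde partner is 2-hydroxy-3,4-dimethoxybenzaldehyde carrying the future C5 oxygen as a tosylate, so only one phenol is free; it comes from symmetric 3,4,5-trimethoxyphenol. Alkaline removal of the tosyl group finishes the synthesis.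

Key step: step 6

Remark: flavone numbering is used for the product series (O1, C2, C3, C4, C4a, C5 to C8, C8a; ring B primed) and benzaldehyde numbering for the aldehydes. The target has no stereocentre, so no configuration has to be set. Cp* is pentamethylcyclopentadienyl.

Step 1
Reactants: 1 3,4,5-trimethoxyphenol
Product: 3 6-hydroxy-2,3,4-trimethoxybenzaldehyde, via hydroxymethylphenol 2 (not isolated)
Conditions: MgCl2, Et3N, (CH2O)n, MeCN, reflux; then 1 M HCl
Reagents that add atoms: paraformaldehyde (as formaldehyde), C=O
Why: The magnesium phenoxide (ArOMgCl) of 1 delivers formaldehyde to an ortho carbon through a six-membered chelate to give hydroxymethylphenol 2, which is oxidised in the same flask by hydride transfer to a second formaldehyde (magnesium-mediated ortho-formylation, Casnati–Skattebøl reaction); the two ortho carbons of 1 are equivalent and are the only unsubstituted ring positions, so a single aldehyde can form.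

Step 2
Reactants: 3 6-hydroxy-2,3,4-trimethoxybenzaldehyde
Product: 4 2-formyl-3,4,5-trimethoxyphenyl 4-methylbenzenesulfonate
Conditions: TsCl, K2CO3, acetone, reflux
Reagents that add atoms: p-toluenesulfonyl chloride, Cc1ccc(S(=O)(=O)Cl)cc1
Why: O-Sulfonylation of the only hydroxyl of 3 (phenol tosylation) masks the future C5 oxygen with a group that tolerates BCl3 and cationic rhodium but is cleaved by hydroxide at the end.

Step 3
Reactants: 4 2-formyl-3,4,5-trimethoxyphenyl 4-methylbenzenesulfonate
Product: 6 2-hydroxy-3,4-dimethoxy-6-(tosyloxy)benzaldehyde, via aryloxydichloroborane 5 (not isolated)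
Conditions: BCl3 (1.1 equiv), CH2Cl2, −78 to 0 °C; then H2O
Reagents that add atoms: none
Why: BCl3 binds the formyl oxygen and the neighbouring C2 methoxy oxygen in a six-membered chelate, so chloride removes only that methyl group (chelation-controlled ortho-demethylation of an aryl methyl ether) to give aryloxydichloroborane 5, which water hydrolyses to the phenol; the other ortho substituent is the inert sulfonate, and one equivalent of BCl3 at low temperature should leave the C3 and C4 methoxy groups untouched.

Step 4
Reactants: 7 2,3-dimethoxybenzoic acid
Product: 8 2,3-dimethoxybenzoyl chloride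
Conditions: (COCl)2, DMF (cat.), CH2Cl2, 0 °C to rt; evaporate
Reagents that add atoms: oxalyl chloride, O=C(Cl)C(=O)Cl
Why: Conversion of a carboxylic acid into its acid chloride through the chloroiminium species formed catalytically from DMF and oxalyl chloride; the aryl methyl ethers are inert and the by-products are volatile.

Step 5
Reactants: 8 2,3-dimethoxybenzoyl chloride; 9 trimethylsulfoxonium iodide
Product: 11 1-(2,3-dimethoxyphenyl)-2-(dimethyloxosulfanylidene)ethanone, via dimethylsulfoxonium methylide 10 (not isolated)
Conditions: 9 (3 equiv), KOtBu (3 equiv), THF, reflux; then 8, 0 °C to rt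
Reagents that add atoms: none
Why: Deprotonation of 9 gives methylide 10, which is acylated at carbon by 8, and a second equivalent of 10 removes the now acidic proton to leave the carbonyl-stabilised ylide (acylation of the Corey–Chaykovsky methylide), which is too weak a nucleophile to be acylated again.

Step 6
Reactants: 6 2-hydroxy-3,4-dimethoxy-6-(tosyloxy)benzaldehyde; 11 1-(2,3-dimethoxyphenyl)-2-(dimethyloxosulfanylidene)ethanone
Product: 14 2',3',7,8-tetramethoxy-5-(tosyloxy)flavone, via 1,3-diketone 12 (not isolated), via 2-hydroxyflavanone hemiketal 13 (not isolated)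
Conditions: [Cp*RhCl2]2 (4 mol %), AgSbF6 (16 mol %), NaOAc (0.5 equiv), AcOH (1 equiv), 11 (1.5 equiv), ClCH2CH2Cl, 80 °C, argon
Reagents that add atoms: none
Why: AgSbF6 removes chloride from [Cp*RhCl2]2 to give a cationic trivalent rhodium acetate that binds the C8a phenoxide of 6 and cleaves the adjacent formyl C–H bond by concerted metalation–deprotonation to a five-membered acyl rhodacycle; ylide 11 then binds through carbon and loses dimethyl sulfoxide to form a rhodium carbene, the acyl group migrates onto the carbene carbon (C3–C4), and protonation by acetic acid releases 1,3-diketone 12 and returns the catalyst. The closest known reaction type is the rhodium-catalysed annulation of salicylaldehydes with sulfoxonium ylides or alkynes to chromones through aldehyde C–H activation, applied here to a more heavily oxygenated aldehyde. Ring C closes when the C8a phenol adds to the aroyl carbonyl of 12 in a 6-exo-trig mode (O1–C2) to give hemiketal 13, which loses water under the acidic conditions to the aromatic pyranone. No stereocentre remains, because the hemiketal carbon of 13 forms as a racemate and becomes trigonal on dehydration. The step needs carbene insertion to outrun decarbonylation of the acyl rhodium and O–H insertion into the phenol, and it needs closure through the correct oxygen; the phenoxide chelate secures the first two by holding the acyl group on a coordinatively saturated Cp* metal and making carbene capture intramolecular, and the tosylate secures the last by leaving the C8a hydroxyl as the only nucleophile, so only the 7,8-dimethoxy pattern can form.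

Step 7
Reactants: 14 2',3',7,8-tetramethoxy-5-(tosyloxy)flavone
Product: 15 5-hydroxy-2',3',7,8-tetramethoxyflavone
Conditions: 2 M aq. KOH, THF/MeOH, 40 °C; then 1 M HCl
Reagents that add atoms: none
Why: Hydroxide attacks the sulfonyl sulfur and expels the C5 phenoxide, a good leaving group because it is conjugated with and chelated by the C4 carbonyl (alkaline hydrolysis of an aryl sulfonate), while the four methyl ethers are inert and the mild temperature with acidic work-up keeps ring C closed.

**Compound list**

1 | 3,4,5-trimethoxyphenol | COc1cc(O)cc(OC)c1OC | starting material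
2 | 2-(hydroxymethyl)-3,4,5-trimethoxyphenol (formed in situ as its magnesium phenoxide) | COc1cc(O)c(CO)c(OC)c1OC | intermediate
3 | 6-hydroxy-2,3,4-trimethoxybenzaldehyde | COc1cc(O)c(C=O)c(OC)c1OC | intermediate
4 | 2-formyl-3,4,5-trimethoxyphenyl 4-methylbenzenesulfonate | COc1cc(OS(=O)(=O)c2ccc(C)cc2)c(C=O)c(OC)c1OC | intermediate
5 | dichloro[2-formyl-5,6-dimethoxy-3-(tosyloxy)phenoxy]borane (formed in situ) | COc1cc(OS(=O)(=O)c2ccc(C)cc2)c(C=O)c(OB(Cl)Cl)c1OC | intermediate
6 | 2-hydroxy-3,4-dimethoxy-6-(tosyloxy)benzaldehyde | COc1cc(OS(=O)(=O)c2ccc(C)cc2)c(C=O)c(O)c1OC | intermediate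
7 | 2,3-dimethoxybenzoic acid | COc1cccc(C(=O)O)c1OC | starting material
8 | 2,3-dimethoxybenzoyl chloride | COc1cccc(C(=O)Cl)c1OC | intermediate
9 | trimethylsulfoxonium iodide | C[S+](C)(C)=O.[I-] | starting material
10 | dimethylsulfoxonium methylide (formed in situ) | C=S(C)(C)=O | intermediate
11 | 1-(2,3-dimethoxyphenyl)-2-(dimethyloxosulfanylidene)ethanone | COc1cccc(C(=O)C=S(C)(C)=O)c1OC | intermediate
12 | 1-(2,3-dimethoxyphenyl)-3-[2-hydroxy-3,4-dimethoxy-6-(tosyloxy)phenyl]propane-1,3-dione (formed in situ) | COc1cccc(C(=O)CC(=O)c2c(O)c(OC)c(OC)cc2OS(=O)(=O)c2ccc(C)cc2)c1OC | intermediate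
13 | 2-(2,3-dimethoxyphenyl)-2-hydroxy-7,8-dimethoxy-5-(tosyloxy)chroman-4-one (racemic, formed in situ) | COc1cccc(C2(O)CC(=O)c3c(OS(=O)(=O)c4ccc(C)cc4)cc(OC)c(OC)c3O2)c1OC | intermediate
14 | 2',3',7,8-tetramethoxy-5-(tosyloxy)flavone | COc1cccc(-c2cc(=O)c3c(OS(=O)(=O)c4ccc(C)cc4)cc(OC)c(OC)c3o2)c1OC | intermediate
15 | 5-hydroxy-2',3',7,8-tetramethoxyflavone | COc1cccc(-c2cc(=O)c3c(O)cc(OC)c(OC)c3o2)c1OC | target

**Step count and risks**

Total step count: 7. Longest linear sequence: 5 steps (steps 1, 2, 3, 6 and 7 from 1); the ylide branch (steps 4 and 5) joins at step 6.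

Steps most likely to fail:

1. Step 6. The formyl group of 6 is flanked by two ortho oxygen substituents, so metalation of its C–H bond may be slow. The acyl rhodium may lose CO before the carbene arrives, the carbene may insert into the phenol O–H bond, or the sequence may stall before dehydration. The fallback replaces C–H activation by a base-mediated C-acylation in the Baker–Venkataraman sense and sets out from 1 and 8. Friedel–Crafts acetylation of 1 (AcOH, BF3·OEt2, 90 °C) should give 1-(6-hydroxy-2,3,4-trimethoxyphenyl)ethanone F1. Tosylation as in step 2 should give 2-acetyl-3,4,5-trimethoxyphenyl 4-methylbenzenesulfonate F2. Chelation-controlled demethylation as in step 3 should give 1-[2-hydroxy-3,4-dimethoxy-6-(tosyloxy)phenyl]ethanone F3. Its dianion (LiN(SiMe3)2, 3 equiv, THF, −78 °C, kept cold to suppress attack of the enolate on the sulfonate) is acylated at carbon with 8 and should give diketone 12 after acidic work-up. The fallback comes back to the route at 12, which is isolated and cyclodehydrated through 13 with catalytic H2SO4 in AcOH at 90 °C to 14.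

2. Step 3. After the first ether cleavage the boron on the C2 oxygen can reach the neighbouring C3 methoxy group and cleave it as well, or conversion may stop early because the electron-poor sulfonate ring weakens the chelate. The fallback turns the over-cleavage into the plan and sets out from 4. Excess BCl3 (3 equiv, CH2Cl2, 0 °C to rt) should remove both the C2 and the C3 methyl groups and give 2,3-dihydroxy-4-methoxy-6-(tosyloxy)benzaldehyde F4. Its dianion (NaH, 2.1 equiv, DMF, 0 °C) should then be methylated once with MeI (1.0 equiv) at the C3 oxygen, the more nucleophilic one because the C2 phenoxide is conjugated with and chelated to the formyl group. This regioselective O-alkylation of a 2,3-dihydroxybenzaldehyde comes back to the route at 6.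

3. Step 7. Hydroxide may add to C2 and open ring C to the diketone. Once the C5 oxygen is free, re-closure can use either ring-A phenol and scramble the 7,8- into the 6,7-dimethoxy pattern (Wessely–Moser-type isomerisation), or the diketone may fragment by retro-Claisen cleavage. The fallback exchanges the sulfonate for one that a soft nucleophile removes at room temperature and sets out from 3. Sulfonylation with 2-nitrobenzenesulfonyl chloride (K2CO3, acetone) should give 2-formyl-3,4,5-trimethoxyphenyl 2-nitrobenzenesulfonate F5. Demethylation as in step 3 should give 2-formyl-3-hydroxy-4,5-dimethoxyphenyl 2-nitrobenzenesulfonate F6. Annulation with 11 under the conditions of step 6 should give 2',3',7,8-tetramethoxy-5-[(2-nitrophenyl)sulfonyloxy]flavone F7. Thiophenol with K2CO3 in DMF at room temperature should then cleave the sulfonate by ipso substitution at the nitroarene carbon (nucleophilic aromatic substitution, after which the aryloxysulfinate anion loses SO2), coming back to the route at 15.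

**Further compounds**

F1 | step 6 | 1-(6-hydroxy-2,3,4-trimethoxyphenyl)ethanone | CC(=O)c1c(O)cc(OC)c(OC)c1OC
F2 | step 6 | 2-acetyl-3,4,5-trimethoxyphenyl 4-methylbenzenesulfonate | CC(=O)c1c(OS(=O)(=O)c2ccc(C)cc2)cc(OC)c(OC)c1OC
F3 | step 6 | 1-[2-hydroxy-3,4-dimethoxy-6-(tosyloxy)phenyl]ethanone | CC(=O)c1c(OS(=O)(=O)c2ccc(C)cc2)cc(OC)c(OC)c1O
F4 | step 3 | 2,3-dihydroxy-4-methoxy-6-(tosyloxy)benzaldehyde | COc1cc(OS(=O)(=O)c2ccc(C)cc2)c(C=O)c(O)c1O
F5 | step 7 | 2-formyl-3,4,5-trimethoxyphenyl 2-nitrobenzenesulfonate | COc1cc(OS(=O)(=O)c2ccccc2[N+](=O)[O-])c(C=O)c(OC)c1OC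
F6 | step 7 | 2-formyl-3-hydroxy-4,5-dimethoxyphenyl 2-nitrobenzenesulfonate | COc1cc(OS(=O)(=O)c2ccccc2[N+](=O)[O-])c(C=O)c(O)c1OC
F7 | step 7 | 2',3',7,8-tetramethoxy-5-[(2-nitrophenyl)sulfonyloxy]flavone | COc1cccc(-c2cc(=O)c3c(OS(=O)(=O)c4ccccc4[N+](=O)[O-])cc(OC)c(OC)c3o2)c1OC
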